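## The problem

The target, (5S,6R,8R,9R,10S,13S)-6β-acetoxy-9α,13;15,16-diepoxylabd-14-ene, is a trans-decalin (rings A and B) whose C9 is the spiro atom of a tetrahydrofuran (ring C: O, C9, C11, C12, C13); C13 is in turn the spiro atom of a 2,3-dihydrofuran (ring D: C13, C14, C15, O, C16). Six stereocentres must be set. C5 and C10 are those of the normal labdane series and can be bought. C6 (axial β-acetoxy), C8 (equatorial α-methyl) and C9 (α-oxygen on a fully substituted carbon next to quaternary C10) lie on the rigid decalin and can be controlled by its β-axial methyl groups C19 and C20. C13 is fully substituted, sits on a flexible chain when it must be made, and is defined only by which of two CH2O arms becomes C14 and which C16, so it needs reagent control. The oxidation pattern is the real difficulty: a chiral-pool decalin such as sclareolide has oxygen at C8 and hydrogen at C9, the reverse of what is needed, and nothing at C6. The sensitive functions are the ring D enol ether (acid opens ring C and gives the 9-hydroxy furan), the tertiary allylic and propargylic C–O bonds met on the way, and the hindered C6 acetate, which does not survive alkoxide. What opens the problem is that C6 and C9 stand 1,4 to each other in ring B: they are the termini of a C6=C7–C8=C9 diene. Dioxygen can bridge them from the α face, and C6 then carries the only hydrogen on a peroxide carbon, so base-induced cleavage can go only one way.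

## Retrosynthesis

**Ring D (O–C15, then C14–C15).** Target 26 is opened at the enol ether O–C15 bond to the homopropargylic alcohol 25. Its alkyne carbon C15 is then cut from C14, leading through acetate 24 and alcohol 23 to aldehyde 22. A lactol dehydration would need acid on the final product; this cut lets the enol ether form last, in an amine-buffered medium, with the acetate already in place. The forward reaction must add the C16 hydroxyl to the terminal alkyne carbon (overall 5-endo) without touching C13.

**C6 and C8 (C6–OAc, C8–H, C6–H).** Aldehyde 22 comes from diol 21 by oxidation of the primary alcohol only. The C8–H bond of 21 is traced to the C7=C8 alkene of allylic alcohol 20, and the C6–H bond of 20 to enone 19. Both centres are thus set from one enone: hydride enters C6 from the open α face, and the resulting 6β-hydroxyl carries hydrogen to the β face of C8. The hydrogenation is placed after ring C closure because a free 9α-hydroxyl would direct to the wrong face, and before the alkyne exists.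

**Ring C (C13–O).** Enone 19 is opened at the C13–O bond to the hydroxy epoxide 18. An epoxide is preferred to an oxocarbenium or haloetherification route because the C13 configuration is then fixed earlier by a reagent and is transferred by inversion. The forward reaction is a 5-exo opening at the tertiary epoxide carbon; it also frees the C14 hydroxyl while C16 stays silylated, which is what keeps the two arms of C13 distinct.

**Key disconnection (C6–O and C9–O).** Hydroxy enone 18 is cut at both ring B C–O bonds, through endoperoxide 17, to the hydrocarbon diene 16. No neighbouring cut makes the hindered tertiary C9–O bond and the C6 oxygen together. The precursor loses two oxygens and one stereocentre. The forward reaction needs α-face addition and (4+2) rather than ene reactivity.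

**Diene (C7–H).** Diene 16 is traced to dienyl triflate 15 and so to enone 13. Dehydrating a C7 alcohol at the ester stage risks elimination toward C11 into conjugation with the ester, and an early diene would have to survive iodination, zinc, palladium and a peroxide. The triflate route fixes the diene position and makes the diene one step before it is used.

**C13 and the chain (epoxide C–O, C12–C13).** Silyl ether 13 comes from epoxy alcohol 12, and 12 from the 2-substituted allylic alcohol 11 by reagent-controlled epoxidation. Alcohol 11 is cut at C12–C13 into alkyl iodide 6 and alkenyl bromide 8, the latter made from 2-bromoprop-2-en-1-ol 7. The sp3–sp2 coupling must tolerate the enone; an organozinc reagent does.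

**Decalin (C12–I, C7=O, C8=C9).** Iodide 6 goes back through hydroxy enone 5, diol 4 and enone ester 3 to the alkene ester 2 and (+)-sclareolide 1. Sclareolide supplies rings A and B, C5, C10, C11 and C12. Its C8 oxygen is used only to create the C8=C9 alkene that activates C7. The ester is kept during the allylic oxidation because it deactivates C11.

## Roads not taken

**Alternative 1:** The cut runs through C4–C5, C9–C10 and C9–O at once, returning rings A and B to the acyclic 16-hydroxygeranylgeranyl diphosphate A2. A class 2 diterpene cyclase of the peregrinol diphosphate synthase type would protonate the terminal alkene, close both rings, shift hydride from C9 to C8 and quench the C9 cation with water, giving 16-hydroxyperegrinol diphosphate A1.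
- Merits: one step builds the decalin with C5, C8, C9 and C10 correct, including the 8α-methyl and 9α-hydroxyl groups. Here it is clearly better than the chosen plan, which spends steps 12, 14 and 15 on C9 and C8.
- Weak points: the enzyme must accept an extra allylic hydroxyl near the diphosphate. A1 has no oxygen at C6 and no handle to put one there, so a second position-selective hydroxylation would be needed. C13 is still an alkene carbon, so ring C with control at C13 and ring D are still to come. Diphosphates limit scale and later reagents.
- Comparison: against the ring economy of A1, the chosen plan places the C6 oxygen in the same step as the C9 oxygen, uses ordinary solution chemistry on a cheap chiral-pool lactone, and fixes C13 with a reagent before any ring is closed on it.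

**Alternative 2:** Only ring D is cut: the C14=C15 bond is traced to the spiro 1,3-oxathiane S,S-dioxide A4. KOH on Al2O3 with CBr2F2 would halogenate next to sulfur, the α-sulfonyl carbanion would close an episulfone, and loss of SO2 would contract the ring to the deacetyl target A3.
- Merits: the enol ether is formed under base, never acid. The sulfone is robust and not reducible, so unlike alkyne 23 it could be carried through a hydrogenation.
- Weak points: it says nothing about C6 and C9. Building A4 needs sulfur on the C14 arm, an O,S-acetal closure and S-oxidation, with the same differentiation of the two arms as in the chosen route and at least as many steps. The dihalocarbene released from CBr2F2 can add to electron-rich alkenes, and the enol ether product is the best trap in the flask. KOH rules out the acetate, so the hindered 6β-hydroxyl of A3 must be acylated after the labile ring exists.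
- Comparison: as an endgame it is about equal in length. The chosen plan closes ring D catalytically with Et3N as the only base, as the last step, with the acetate in place. The two are compatible, but the lactol fallback below is shorter than a detour through A4.

**Alternative 3:** The cut removes C9–C10 and C9–O, opening rings B and C to the monocyclic keto alcohol A6, a 2,6,6-trimethylcyclohexene carrying the whole chain. Strong acid would condense the C13 hydroxyl with the C9 ketone to a five-membered oxocarbenium ion; C10 of the ring A alkene attacks it, and loss of H6 gives the 9,13-epoxylabd-5-ene A5.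
- Merits: convergent; the tertiary C9–O bond and quaternary C10 form in one step; ring A analogues are accessible because no chiral pool is needed. The C8 methyl arrives with the fragment, so no late hydrogenation is required, an advantage over step 15.
- Weak points: C8 is α to the ketone and to the oxocarbenium ion, so it can epimerise through the enol ether under the conditions of the key step. Two adjacent fully substituted carbons must be joined by a tetrasubstituted alkene attacking a fully substituted cation. The configurations of C9 and C10 relative to C8 and C13 depend on the folding of a flexible chain. The C5 cation may suffer a methyl shift from C4. A5 still lacks the C6 oxygen; α-face hydroboration would give the 6α-alcohol, which needs oxidation and reduction to invert. A6 needs two separate enantioselective operations.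
- Comparison: more convergent and more general. The chosen plan buys rings A and B with C5 and C10 and lets the rigid decalin control C9, C6 and C8 in turn, at the cost of more functional-group steps.

Key step: step 12

## Route

Remark on the chemistry: labdane numbering is kept for every intermediate (C11 and C12 come from sclareolide, C13, C14 and C16 from 2-bromoprop-2-en-1-ol, C15 from the diazophosphonate). Diol 4 is carried as a mixture of C7 epimers because C7 becomes sp2 again in step 4.

Step 1
Reactants: 1 (+)-sclareolide
Product: 2 methyl 13,14,15,16-tetranorlabd-8-en-12-oate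
Conditions: conc. H2SO4, MeOH, rt then 60 °C
Reagents that add atoms: methanol, CO
Why: Acid-catalysed lactone methanolysis with E1 elimination: the tertiary C8–O bond ionises, H9 is lost and the acid is esterified (Fischer esterification); under equilibrating acid the tetrasubstituted C8=C9 alkene should predominate, and minor alkene isomers can be removed on AgNO3-impregnated silica. No stereocentre is formed.

Step 2
Reactants: 2 methyl 13,14,15,16-tetranorlabd-8-en-12-oate
Product: 3 methyl 7-oxo-13,14,15,16-tetranorlabd-8-en-12-oate
Conditions: CrO3, 3,5-dimethylpyrazole, CH2Cl2, −20 °C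
Reagents that add atoms: chromium trioxide, O=[Cr](=O)=O
Why: Chromium-mediated allylic oxidation: the ring methylene C7 is the most electron-rich and accessible allylic position, C11 is deactivated by the adjacent ester carbonyl, and the C17 methyl reacts more slowly than a methylene, so the 8-en-7-one is expected.

Step 3
Reactants: 3 methyl 7-oxo-13,14,15,16-tetranorlabd-8-en-12-oate
Product: 4 13,14,15,16-tetranorlabd-8-ene-7,12-diol (C7 epimers)
Conditions: iBu2AlH, CH2Cl2, −78 to 0 °C; aq. potassium sodium tartrate
Reagents that add atoms: none
Why: Hydride reduction of the ester and 1,2-reduction of the enone in one operation; the C7 configuration is irrelevant because this alcohol is oxidised again in step 4.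

Step 4
Reactants: 4 13,14,15,16-tetranorlabd-8-ene-7,12-diol
Product: 5 12-hydroxy-13,14,15,16-tetranorlabd-8-en-7-one
Conditions: MnO2, CH2Cl2, rt
Reagents that add atoms: none
Why: Chemoselective allylic oxidation: MnO2 oxidises only the allylic C7 alcohol, while the homoallylic primary C12 alcohol is not activated; the enone is restored without a protecting group.

Step 5
Reactants: 5 12-hydroxy-13,14,15,16-tetranorlabd-8-en-7-one
Product: 6 12-iodo-13,14,15,16-tetranorlabd-8-en-7-one
Conditions: I2, PPh3, imidazole, CH2Cl2, 0 °C to rt
Reagents that add atoms: iodine, II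
Why: Appel-type iodination of a primary alcohol by SN2 displacement of the alkoxyphosphonium ion; the enone is inert.

Step 6
Reactants: 7 2-bromoprop-2-en-1-ol
Product: 8 (2-bromoprop-2-en-1-yloxy)(tert-butyl)dimethylsilane
Conditions: TBSCl, imidazole, CH2Cl2, rt
Reagents that add atoms: tert-butyldimethylsilyl chloride, CC(C)(C)[Si](C)(C)Cl
Why: Standard silylation of a primary alcohol; the silyl ether keeps the hydroxyl from protonating the valuable organozinc reagent in step 7.

Step 7
Reactants: 6 12-iodo-13,14,15,16-tetranorlabd-8-en-7-one; 8 (2-bromoprop-2-en-1-yloxy)(tert-butyl)dimethylsilane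
Product: 11 16-hydroxy-15-norlabda-8,13(14)-dien-7-one, via alkylzinc iodide 9 (not isolated), via silyl ether 10 (not isolated)
Conditions: Zn dust, LiCl, THF, 40 °C; then 8, PdCl2(dppf) (5 mol %), THF, 50 °C; then 1 M HCl, MeOH, rt
Reagents that add atoms: none
Why: Negishi sp3–sp2 coupling forms C12–C13: LiCl-assisted zinc insertion into the primary C–I bond tolerates the ketone, and the dppf ligand favours reductive elimination over β-hydride elimination after transmetalation to the oxidative-addition product of 8. Acid methanolysis in the same flask removes the primary TBS group.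

Step 8
Reactants: 11 16-hydroxy-15-norlabda-8,13(14)-dien-7-one
Product: 12 (13S)-13,14-epoxy-16-hydroxy-15-norlabd-8-en-7-one
Conditions: Ti(OiPr)4 (10 mol %), L-(+)-diethyl tartrate (12 mol %), tBuOOH, 4 Å molecular sieves, CH2Cl2, −20 °C
Reagents that add atoms: tert-butyl hydroperoxide, CC(C)(C)OO
Why: Sharpless asymmetric epoxidation: the tartrate alone decides the face because the allylic alcohol is remote from the decalin, and L-(+)-diethyl tartrate delivers oxygen in the sense that turns 2-methylprop-2-en-1-ol into (S)-2-methylglycidol, so the 13S epoxy alcohol is expected. The electron-poor enone alkene is not epoxidised by the Ti(OiPr)4–tartrate–tBuOOH system.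

Step 9
Reactants: 12 (13S)-13,14-epoxy-16-hydroxy-15-norlabd-8-en-7-one
Product: 13 16-(tert-butyldiphenylsilyloxy)-13,14-epoxy-15-norlabd-8-en-7-one
Conditions: TBDPSCl, imidazole, DMF, rt
Reagents that add atoms: tert-butyldiphenylsilyl chloride, CC(C)(C)[Si](Cl)(c1ccccc1)c1ccccc1
Why: Silylation of the primary epoxy alcohol; TBDPS is chosen over TBS because it must survive the acid of step 13 and must not migrate to the C14 hydroxyl formed there, which would exchange the two arms of C13 and erase its configuration.

Step 10
Reactants: 13 16-(tert-butyldiphenylsilyloxy)-13,14-epoxy-15-norlabd-8-en-7-one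
Product: 15 16-(tert-butyldiphenylsilyloxy)-13,14-epoxy-15-norlabda-6,8-dien-7-yl trifluoromethanesulfonate, via potassium dienolate 14 (not isolated)
Conditions: KN(SiMe3)2, THF, −78 °C; then PhNTf2, −78 to 0 °C
Reagents that add atoms: N-phenylbis(trifluoromethanesulfonimide), O=S(=O)(N(c1ccccc1)S(=O)(=O)C(F)(F)F)C(F)(F)F
Why: Kinetic deprotonation of the enone at the α' carbon C6 gives the cross-conjugated dienolate, which is O-sulfonylated (enol triflate formation); the hindered amide base at −78 °C should leave the epoxide and the γ-hydrogens at C11 alone.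

Step 11
Reactants: 15 16-(tert-butyldiphenylsilyloxy)-13,14-epoxy-15-norlabda-6,8-dien-7-yl trifluoromethanesulfonate
Product: 16 16-(tert-butyldiphenylsilyloxy)-13,14-epoxy-15-norlabda-6,8-diene
Conditions: Pd(OAc)2 (5 mol %), PPh3 (10 mol %), HCO2H, nBu3N, DMF, 60 °C
Reagents that add atoms: none
Why: Palladium-catalysed formate reduction of an enol triflate (oxidative addition, formate exchange, decarboxylation, C–H reductive elimination) replaces OTf by H without moving the double bonds, so the homoannular 6,8-diene is formed with defined regiochemistry; the amine-buffered formate should not open the epoxide.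

Step 12
Reactants: 16 16-(tert-butyldiphenylsilyloxy)-13,14-epoxy-15-norlabda-6,8-diene
Product: 18 9α-hydroxy-16-(tert-butyldiphenylsilyloxy)-13,14-epoxy-15-norlabd-7-en-6-one, via endoperoxide 17 (not isolated)
Conditions: O2, tetraphenylporphyrin (cat.), hν (visible), CH2Cl2, −20 °C; then Et3N, 0 °C to rt
Reagents that add atoms: dioxygen, O=O
Why: Sensitised singlet oxygen adds suprafacially to the termini C6 and C9 of the ring B diene in a (4+2) cycloaddition to give the 6α,9α-epidioxide 17; Et3N then removes H6, the only hydrogen on a peroxide-bearing carbon, and the O–O bond breaks (Kornblum–DeLaMare rearrangement) to the C6 ketone and the C9 alkoxide, which is protonated to the tertiary alcohol. The closest known reactions are the photooxygenation of steroidal 5,7-dienes and decalin 6,8-dienes to α-face endoperoxides and their amine-induced opening to γ-hydroxy enones. No ring of the target is closed: the six-membered 1,2-dioxene bridge, formed by concerted (4+2) closure, is transient and is opened in the same flask. The one new stereocentre that survives, C9, is set by the β-axial methyl groups C20 (on C10, next to C9) and C19 (1,3 to C6), which leave only the α face of the diene open; the C6 centre of 17 is erased when the ketone forms. The step needs (4+2) addition to win over ene reactions at C11, C17 and C5, which the locked s-cis geometry of the homoannular diene secures, and it needs the epoxide and silyl ether to stay inert, as they are towards singlet oxygen and a tertiary amine at or below room temperature. Both C–O bonds, including the hindered tertiary C9–O bond, are thus made on a hydrocarbon diene, and the remaining C7=C8 enone is the handle for C6 and C8.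

Step 13
Reactants: 18 9α-hydroxy-16-(tert-butyldiphenylsilyloxy)-13,14-epoxy-15-norlabd-7-en-6-one
Product: 19 (13S)-9α,13-epoxy-14-hydroxy-16-(tert-butyldiphenylsilyloxy)-15-norlabd-7-en-6-one
Conditions: (+)-camphor-10-sulfonic acid (10 mol %), CH2Cl2, 0 °C
Reagents that add atoms: none
Why: Acid-catalysed intramolecular epoxide opening closes ring C: the 9α-hydroxyl attacks the tertiary epoxide carbon C13 in a 5-exo-tet closure, favoured by ring size and by Markovnikov polarisation, with inversion at C13. The C9 hydroxyl should not ionise because the cation would sit at the γ-position of an enone.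

Step 14
Reactants: 19 (13S)-9α,13-epoxy-14-hydroxy-16-(tert-butyldiphenylsilyloxy)-15-norlabd-7-en-6-one
Product: 20 (13S)-9α,13-epoxy-16-(tert-butyldiphenylsilyloxy)-15-norlabd-7-ene-6β,14-diol
Conditions: NaBH4, CeCl3·7H2O, MeOH, −20 to 0 °C
Reagents that add atoms: none
Why: Luche 1,2-reduction; the β face of the C6 carbonyl is blocked by the axial methyl groups C19 and C20, so hydride enters from the α face and the axial 6β-alcohol results.

Step 15
Reactants: 20 (13S)-9α,13-epoxy-16-(tert-butyldiphenylsilyloxy)-15-norlabd-7-ene-6β,14-diol
Product: 21 (13S)-9α,13-epoxy-16-(tert-butyldiphenylsilyloxy)-15-norlabdane-6β,14-diol (8α-methyl)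
Conditions: H2 (1 atm), [Ir(cod)(PCy3)(py)]PF6 (10 mol %), CH2Cl2, rt
Reagents that add atoms: none
Why: Hydroxyl-directed homogeneous hydrogenation: the pseudoaxial allylic 6β-hydroxyl binds iridium, and both hydrogens are delivered to the β face of C7=C8, placing H8 β and the C17 methyl α (equatorial). An allylic hydroxyl is a stronger director than the ring C ether oxygen on the α face.

Step 16
Reactants: 21 (13S)-9α,13-epoxy-16-(tert-butyldiphenylsilyloxy)-15-norlabdane-6β,14-diol
Product: 22 9α,13-epoxy-6β-hydroxy-16-(tert-butyldiphenylsilyloxy)-15-norlabdan-14-al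
Conditions: TEMPO (10 mol %), PhI(OAc)2, CH2Cl2, rt
Reagents that add atoms: none
Why: Oxoammonium oxidation is strongly selective for primary over secondary alcohols, and the axial 6β-hydroxyl is further shielded by C19 and C20; the aldehyde has no α-hydrogen and cannot epimerise.

Step 17
Reactants: 22 9α,13-epoxy-6β-hydroxy-16-(tert-butyldiphenylsilyloxy)-15-norlabdan-14-al
Product: 23 9α,13-epoxy-16-(tert-butyldiphenylsilyloxy)labd-14-yn-6β-ol
Conditions: dimethyl (1-diazo-2-oxopropyl)phosphonate, K2CO3, MeOH, 0 °C to rt
Reagents that add atoms: dimethyl (1-diazo-2-oxopropyl)phosphonate, COP(=O)(OC)C(=[N+]=[N-])C(C)=O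
Why: Seyferth–Gilbert homologation in the Ohira–Bestmann version: methanolysis frees the diazomethylphosphonate anion, which adds to the aldehyde; loss of phosphate and N2 and a 1,2-shift give the terminal alkyne, adding C15. The quaternary α-carbon cannot epimerise.

Step 18
Reactants: 23 9α,13-epoxy-16-(tert-butyldiphenylsilyloxy)labd-14-yn-6β-ol
Product: 24 6β-acetoxy-9α,13-epoxy-16-(tert-butyldiphenylsilyloxy)labd-14-yne
Conditions: Ac2O, Et3N, DMAP (cat.), CH2Cl2, 40 °C
Reagents that add atoms: acetic anhydride, CC(=O)OC(C)=O
Why: DMAP-catalysed acylation; the hindered axial 6β-alcohol needs the nucleophilic catalyst and mild warming, and no other group in 23 can be acylated.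

Step 19
Reactants: 24 6β-acetoxy-9α,13-epoxy-16-(tert-butyldiphenylsilyloxy)labd-14-yne
Product: 25 6β-acetoxy-9α,13-epoxylabd-14-yn-16-ol
Conditions: Bu4NF, AcOH, THF, 0 °C to rt
Reagents that add atoms: none
Why: Fluoride cleavage of the silyl ether, buffered with acetic acid so that the C6 acetate is neither cleaved nor shifted.

Step 20
Reactants: 25 6β-acetoxy-9α,13-epoxylabd-14-yn-16-ol
Product: 26 (5S,6R,8R,9R,10S,13S)-6β-acetoxy-9α,13;15,16-diepoxylabd-14-ene
Conditions: Mo(CO)6 (30 mol %), Et3N, Et2O, hν (350 nm), rt
Reagents that add atoms: none
Why: Alkynol cycloisomerisation through a Mo(CO)5 vinylidene: Et3N·Mo(CO)5 turns the terminal alkyne into a vinylidene, the C16 hydroxyl adds to its electrophilic carbon C15 (overall 5-endo closure), and amine-mediated proton transfer releases the 2,3-dihydrofuran. The medium stays basic, which suits the acid-labile enol ether (purification on Et3N-deactivated silica), and C13 is not touched.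

## Compound list

1 | (+)-sclareolide | C1C[C@@]3(C)OC(=O)C[C@@H]3[C@@]2(C)CCCC(C)(C)[C@H]12 | starting material
2 | methyl (5S,10S)-13,14,15,16-tetranorlabd-8-en-12-oate | C1CC(C)=C(CC(=O)OC)[C@@]2(C)CCCC(C)(C)[C@H]12 | intermediate
3 | methyl 7-oxo-13,14,15,16-tetranorlabd-8-en-12-oate | C1C(=O)C(C)=C(CC(=O)OC)[C@@]2(C)CCCC(C)(C)[C@H]12 | intermediate
4 | 13,14,15,16-tetranorlabd-8-ene-7,12-diol (C7 epimers) | C1C(O)C(C)=C(CCO)[C@@]2(C)CCCC(C)(C)[C@H]12 | intermediate
5 | 12-hydroxy-13,14,15,16-tetranorlabd-8-en-7-one | C1C(=O)C(C)=C(CCO)[C@@]2(C)CCCC(C)(C)[C@H]12 | intermediate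
6 | 12-iodo-13,14,15,16-tetranorlabd-8-en-7-one | C1C(=O)C(C)=C(CCI)[C@@]2(C)CCCC(C)(C)[C@H]12 | intermediate
7 | 2-bromoprop-2-en-1-ol | C=C(Br)CO | starting material
8 | (2-bromoprop-2-en-1-yloxy)(tert-butyl)dimethylsilane | C=C(Br)CO[Si](C)(C)C(C)(C)C | intermediate
9 | (7-oxo-13,14,15,16-tetranorlabd-8-en-12-yl)zinc iodide | C1C(=O)C(C)=C(CC[Zn]I)[C@@]2(C)CCCC(C)(C)[C@H]12 | intermediate (not isolated)
10 | 16-(tert-butyldimethylsilyloxy)-15-norlabda-8,13(14)-dien-7-one | C1C(=O)C(C)=C(CCC(=C)CO[Si](C)(C)C(C)(C)C)[C@@]2(C)CCCC(C)(C)[C@H]12 | intermediate (not isolated)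
11 | 16-hydroxy-15-norlabda-8,13(14)-dien-7-one | C1C(=O)C(C)=C(CCC(=C)CO)[C@@]2(C)CCCC(C)(C)[C@H]12 | intermediate
12 | (13S)-13,14-epoxy-16-hydroxy-15-norlabd-8-en-7-one | C1C(=O)C(C)=C(CC[C@]3(CO)CO3)[C@@]2(C)CCCC(C)(C)[C@H]12 | intermediate
13 | 16-(tert-butyldiphenylsilyloxy)-13,14-epoxy-15-norlabd-8-en-7-one (epoxide as in 12) | C1C(=O)C(C)=C(CC[C@]3(CO[Si](c4ccccc4)(c4ccccc4)C(C)(C)C)CO3)[C@@]2(C)CCCC(C)(C)[C@H]12 | intermediate
14 | potassium 6,8-dien-7-olate of 13 | C1=C([O-])C(C)=C(CC[C@]3(CO[Si](c4ccccc4)(c4ccccc4)C(C)(C)C)CO3)[C@@]2(C)CCCC(C)(C)[C@H]12.[K+] | intermediate (not isolated)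
15 | 16-(tert-butyldiphenylsilyloxy)-13,14-epoxy-15-norlabda-6,8-dien-7-yl trifluoromethanesulfonate | C1=C(OS(=O)(=O)C(F)(F)F)C(C)=C(CC[C@]3(CO[Si](c4ccccc4)(c4ccccc4)C(C)(C)C)CO3)[C@@]2(C)CCCC(C)(C)[C@H]12 | intermediate
16 | 16-(tert-butyldiphenylsilyloxy)-13,14-epoxy-15-norlabda-6,8-diene | C1=CC(C)=C(CC[C@]3(CO[Si](c4ccccc4)(c4ccccc4)C(C)(C)C)CO3)[C@@]2(C)CCCC(C)(C)[C@H]12 | intermediate
17 | 6α,9α-epidioxy-16-(tert-butyldiphenylsilyloxy)-13,14-epoxy-15-norlabd-7-ene | [C@H]1(OO4)C=C(C)[C@]4(CC[C@]3(CO[Si](c5ccccc5)(c5ccccc5)C(C)(C)C)CO3)[C@@]2(C)CCCC(C)(C)[C@H]12 | intermediate (not isolated)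
18 | 9α-hydroxy-16-(tert-butyldiphenylsilyloxy)-13,14-epoxy-15-norlabd-7-en-6-one | O=C1C=C(C)[C@](O)(CC[C@]3(CO[Si](c4ccccc4)(c4ccccc4)C(C)(C)C)CO3)[C@@]2(C)CCCC(C)(C)[C@H]12 | intermediate
19 | (13S)-9α,13-epoxy-14-hydroxy-16-(tert-butyldiphenylsilyloxy)-15-norlabd-7-en-6-one | O=C1C=C(C)[C@]2(CC[C@@](CO[Si](c3ccccc3)(c3ccccc3)C(C)(C)C)(CO)O2)[C@@]2(C)CCCC(C)(C)[C@H]12 | intermediate
20 | (13S)-9α,13-epoxy-16-(tert-butyldiphenylsilyloxy)-15-norlabd-7-ene-6β,14-diol | O[C@@H]1C=C(C)[C@]2(CC[C@@](CO[Si](c3ccccc3)(c3ccccc3)C(C)(C)C)(CO)O2)[C@@]2(C)CCCC(C)(C)[C@H]12 | intermediate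
21 | (13S)-9α,13-epoxy-16-(tert-butyldiphenylsilyloxy)-15-norlabdane-6β,14-diol (8α-methyl, 8β-H) | O[C@@H]1C[C@@H](C)[C@]2(CC[C@@](CO[Si](c3ccccc3)(c3ccccc3)C(C)(C)C)(CO)O2)[C@@]2(C)CCCC(C)(C)[C@H]12 | intermediate
22 | 9α,13-epoxy-6β-hydroxy-16-(tert-butyldiphenylsilyloxy)-15-norlabdan-14-al (C13 as in 21) | O[C@@H]1C[C@@H](C)[C@]2(CC[C@@](CO[Si](c3ccccc3)(c3ccccc3)C(C)(C)C)(C=O)O2)[C@@]2(C)CCCC(C)(C)[C@H]12 | intermediate
23 | 9α,13-epoxy-16-(tert-butyldiphenylsilyloxy)labd-14-yn-6β-ol (C13 as in 21) | O[C@@H]1C[C@@H](C)[C@]2(CC[C@@](CO[Si](c3ccccc3)(c3ccccc3)C(C)(C)C)(C#C)O2)[C@@]2(C)CCCC(C)(C)[C@H]12 | intermediate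
24 | 6β-acetoxy-9α,13-epoxy-16-(tert-butyldiphenylsilyloxy)labd-14-yne | CC(=O)O[C@@H]1C[C@@H](C)[C@]2(CC[C@@](CO[Si](c3ccccc3)(c3ccccc3)C(C)(C)C)(C#C)O2)[C@@]2(C)CCCC(C)(C)[C@H]12 | intermediate
25 | 6β-acetoxy-9α,13-epoxylabd-14-yn-16-ol | CC(=O)O[C@@H]1C[C@@H](C)[C@]2(CC[C@@](CO)(C#C)O2)[C@@]2(C)CCCC(C)(C)[C@H]12 | intermediate
26 | (5S,6R,8R,9R,10S,13S)-6β-acetoxy-9α,13;15,16-diepoxylabd-14-ene | CC(=O)O[C@@H]1C[C@@H](C)[C@]2(CC[C@@]3(C=COC3)O2)[C@@]2(C)CCCC(C)(C)[C@H]12 | target

## Step count and least certain steps

Total step count: 20. Longest linear sequence: 19 steps (steps 1 to 5 and 7 to 20, from sclareolide); step 6 is a one-step side branch.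

**Step 12 (key step).** The most likely failure is a slow base-induced opening: H6 lies close to the C4 methyl groups, so the amine may reach it poorly, and the peroxide can then decompose by homolysis. Ene reaction could also compete with cycloaddition. Fallback: from endoperoxide 17, isolated cold, the O–O bond is cleaved reductively with SmI2 in THF at −78 °C to the 7-ene-6α,9α-diol F1. The allylic secondary hydroxyl at C6 is then oxidised with MnO2, and the sequence rejoins the route at 18. A reduction and an oxidation replace the rearrangement.

**Step 15.** The risk is delivery of hydrogen to the wrong face through competing binding of iridium by the ring C ether oxygen or the primary C14 hydroxyl, or slow turnover at a trisubstituted alkene next to a fully substituted carbon. Fallback: from 20, hydrogen-atom-transfer hydrogenation (Mn(dpm)3, PhSiH3, tBuOOH, iPrOH) gives 21 directly. The tertiary C8 radical is reduced under product-stability control, which favours the equatorial 8α-methyl group, so the outcome no longer depends on which oxygen binds a metal. No compound outside the list is formed (entry F0).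

**Step 20.** The propargylic C13–O bond of ring C may ionise at the vinylidene stage, turnover may be poor next to the quaternary carbon, and the enol ether may hydrolyse during isolation. Fallback: from 24, hydroboration with dicyclohexylborane and buffered NaBO3 oxidation gives aldehyde F2 (anti-Markovnikov hydration). Bu4NF with AcOH removes the silyl group and the hydroxy aldehyde closes to lactol F3. Mesylation with MsCl and Et3N followed by warming eliminates the anomeric sulfonate and rejoins the route at 26.

**Step 7.** Zinc insertion may be incomplete, or the organozinc reagent may be lost by protonation or β-hydride elimination before coupling. Fallback: from 6 and 8, nickel-catalysed reductive cross-electrophile coupling (NiI2, 4,4'-di-tert-butyl-2,2'-bipyridine, Mn powder, NaI, DMPU), in which the alkyl radical from 6 is captured by the alkenylnickel species from 8, gives silyl ether 10. This is methanolysed to 11 as before. No compound outside the list is formed (entry F0).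

**Step 10.** Deprotonation may occur partly at C11 (γ) instead of C6, or the amide base may attack the epoxide, giving mixed enol triflates. Fallback: from 13, Luche reduction (NaBH4, CeCl3·7H2O) gives the allylic alcohol F4. Dehydration with the Burgess reagent (methyl N-(triethylammoniosulfonyl)carbamate) by syn elimination, for which only the C6 hydrogens are available, rejoins the route at 16.

## Further compounds

F1 | step 12 | 16-(tert-butyldiphenylsilyloxy)-13,14-epoxy-15-norlabd-7-ene-6α,9α-diol | O[C@H]1C=C(C)[C@](O)(CC[C@]3(CO[Si](c4ccccc4)(c4ccccc4)C(C)(C)C)CO3)[C@@]2(C)CCCC(C)(C)[C@H]12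
F0 | step 15 | none | none
F2 | step 20 | 6β-acetoxy-9α,13-epoxy-16-(tert-butyldiphenylsilyloxy)labdan-15-al | CC(=O)O[C@@H]1C[C@@H](C)[C@]2(CC[C@@](CO[Si](c3ccccc3)(c3ccccc3)C(C)(C)C)(CC=O)O2)[C@@]2(C)CCCC(C)(C)[C@H]12
F3 | step 20 | 6β-acetoxy-9α,13;15,16-diepoxylabdan-15-ol (C15 epimers) | CC(=O)O[C@@H]1C[C@@H](C)[C@]2(CC[C@@]3(CC(O)OC3)O2)[C@@]2(C)CCCC(C)(C)[C@H]12
F0 | step 7 | none | none
F4 | step 10 | 16-(tert-butyldiphenylsilyloxy)-13,14-epoxy-15-norlabd-8-en-7-ol (C7 epimers) | C1C(O)C(C)=C(CC[C@]3(CO[Si](c4ccccc4)(c4ccccc4)C(C)(C)C)CO3)[C@@]2(C)CCCC(C)(C)[C@H]12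
A1 | alternative 1 | 16-hydroxyperegrinol diphosphate | C1C[C@@H](C)[C@](O)(CC/C(CO)=C/COP(=O)(O)OP(=O)(O)O)[C@@]2(C)CCCC(C)(C)[C@H]12
A2 | alternative 1 | 16-hydroxygeranylgeranyl diphosphate | OP(=O)(O)OP(=O)(O)OC/C=C(CO)/CC/C=C(C)/CC/C=C(C)/CCC=C(C)C
A3 | alternative 2 | 6β-hydroxy-9α,13;15,16-diepoxylabd-14-ene | O[C@@H]1C[C@@H](C)[C@]2(CC[C@@]3(C=COC3)O2)[C@@]2(C)CCCC(C)(C)[C@H]12
A4 | alternative 2 | spiro 1,3-oxathiane S,S-dioxide precursor (C13 spiro; ring C13, C14, S, C15, O, C16) | O[C@@H]1C[C@@H](C)[C@]2(CC[C@@]3(CS(=O)(=O)COC3)O2)[C@@]2(C)CCCC(C)(C)[C@H]12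
A5 | alternative 3 | 9α,13-epoxylabd-5-ene with 14-benzyloxy and 16-(tert-butyldiphenylsilyloxy) groups | C=1C[C@@H](C)[C@]2(CC[C@@](CO[Si](c3ccccc3)(c3ccccc3)C(C)(C)C)(COCc3ccccc3)O2)[C@@]2(C)CCCC(C)(C)C=12
A6 | alternative 3 | monocyclic 9-keto 13-hydroxy precursor (2,6,6-trimethylcyclohexene with the C6 to C16 chain) | CC1=C(CC[C@@H](C)C(=O)CC[C@@](O)(CO[Si](c2ccccc2)(c2ccccc2)C(C)(C)C)COCc2ccccc2)C(C)(C)CCC1
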